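**Assumption:** plumeria-iridoid numbering is used (C1 acetal CH, O2, C3=C4 bearing CO2Me, C5, C6, C7, C8, C9, C10 on C8, C11, C12 lactone C=O, C13 benzylidene CH). Genipin, allyl diethylphosphonoacetate, PhSeCl and 4-(TBSO)benzaldehyde are taken as commercial. "β"/convex means the face carrying H-5 and H-9.

## Retrosynthetic overview

1. Prismatomerin ⇐ desilylation ⇐ Horner–Wadsworth–Emmons olefination (C11=C13, E) of tetracyclic α-phosphono lactone 8 with aldehyde 9.
2. γ-Lactone (C8–O) and the C6=C7 alkene ⇐ selenolactonization / selenoxide elimination of γ,δ-unsaturated acid 5.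
3. C10–C11 bond and the C10 stereocentre ⇐ new DDQ-mediated dehydrogenative C–H alkylation of the allylic acetal-ether CH2 of 1,10-anhydrogenipin 2 with phosphonoacetate 3.
4. THF acetal ring (C1–O–C10) ⇐ intramolecular transacetalization of genipin 1, which supplies C5, C9, the CO2Me-dihydropyran and the cyclopentene.
5. Ring order: dihydropyran + cyclopentene (chiral pool) → THF acetal → γ-lactone → benzylidene.

## Route

**Step 1**
Reactants: 1, genipin
Product: 2, 1,10-anhydrogenipin, (1S,5S,9S): genipin with O-10 bonded to C1 (C1–O cis to C8, i.e. α); C7=C8 retained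
Conditions: PPTS (10 mol %), 4 Å MS, CH2Cl2 (0.01 M), 40 °C
Reagents that add atoms: none (loss of H2O)
Why: Acid-catalysed intramolecular transacetalization; the C1 oxocarbenium is trapped by the C10–OH, and the two-atom tether through C8/C9 allows only the cis-fused THF, which fixes C1 (C1 epimerizes through the cation).

**Step 2**
Reactants: 2, 1,10-anhydrogenipin; 3, allyl diethylphosphonoacetate
Product: 4, allyl (diethoxyphosphoryl)[(1R,5S,9S,10R)-1,10-anhydrogenipin-10-yl]acetate; the new C10 substituent is on the convex face (cis to H-1 and H-9); C11 epimer mixture (inconsequential). The 1S→1R change is a CIP priority change only.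
Conditions: DDQ (1.3 equiv), 3 (3 equiv), Mg(ClO4)2 (0.5 equiv), 2,6-dichloropyridine (2 equiv), 4 Å MS, ClCH2CH2Cl, 0 °C → rt
Reagents that add atoms: allyl diethylphosphonoacetate (3), C=CCOC(=O)CP(=O)(OCC)OCC
Why: Proposed new method: cross-dehydrogenative C–H alkylation of a bicyclic allylic acetal-ether — DDQ abstracts hydride from C10–H (α-oxy, allylic, aligned with the C7=C8 π system) to give a conjugated oxocarbenium ion, which the Mg-chelated phosphonoacetate enol(ate) (deprotonated by DDQH⁻) attacks Ferrier-type at C10 (1,2, restoring C7=C8) from the convex face anti to the cis-fused pyran, setting C10; the closest known chemistry is DDQ-mediated oxidative coupling of isochromans and other benzylic/allylic ethers with malonates and silyl enol ethers, not yet shown on an allylic ether whose oxygen is part of an acetal, nor with phosphonoacetates.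

**Step 3**
Reactants: 4
Product: 5, (diethoxyphosphoryl)[(1R,5S,9S,10R)-1,10-anhydrogenipin-10-yl]acetic acid (C11 epimers)
Conditions: Pd(PPh3)4 (5 mol %), PhSiH3 (2 equiv), CH2Cl2, 0 °C → rt; pH 4 aqueous work-up; used crude
Reagents that add atoms: none
Why: Tsuji–Trost deallylation with a neutral hydride scavenger frees the acid without base or acid, so the acetal, the β-alkoxyacrylate and the C15 methyl ester are untouched (no amine is used, to avoid addition at C3).

**Step 4**
Reactants: 5; 6, phenylselenenyl chloride
Product: 7, (1R,5S,7R,8S,9S,10R)-11-(diethoxyphosphoryl)-7-(phenylselanyl) tetracyclic lactone: the C12 carboxylate O is bonded to C8 (β, cis to H-9), PhSe is on C7 (α, trans to that O), C6 is CH2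
Conditions: PhSeCl (1.2 equiv), Et3N (1.2 equiv), CH2Cl2, −78 → −20 °C
Reagents that add atoms: phenylselenenyl chloride (6), Cl[Se]c1ccccc1
Why: 5-exo Markovnikov selenolactonization of a γ,δ-unsaturated acid; the carboxylate sits on the convex face of C10 and can reach the tertiary C8 only from that face (the only cis-fused outcome), so anti addition sets C8 with selenium on C7 α.

**Step 5**
Reactants: 7
Product: 8, (1R,5S,8S,9S,10R)-11-(diethoxyphosphoryl) tetracyclic lactone with C6=C7 (the prismatomerin core carrying P(O)(OEt)2 and H on C11 in place of the benzylidene)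
Conditions: 30% H2O2, pyridine, CH2Cl2, 0 °C → rt
Reagents that add atoms: none
Why: Selenide oxidation and selenoxide syn-elimination; C8 is quaternary, so the only syn β-hydrogen is H-6α and the alkene forms regiospecifically at C6=C7.

**Step 6**
Reactants: 8; 9, 4-(tert-butyldimethylsilyloxy)benzaldehyde
Product: 10, O-TBS-prismatomerin, (1R,5S,8S,9S,10S), 11(13)-E
Conditions: LiCl (3 equiv), DBU (1.2 equiv), 9 (1.5 equiv), MeCN, 0 °C → rt
Reagents that add atoms: 4-(tert-butyldimethylsilyloxy)benzaldehyde (9), O=Cc1ccc(O[Si](C)(C)C(C)(C)C)cc1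
Why: Horner–Wadsworth–Emmons olefination under Masamune–Roush conditions; α-phosphono-γ-lactones give the E-arylidene (aryl trans to C=O) with aryl aldehydes, and the mild base avoids strong-base enolization at C5 and limits retro-oxa-Michael opening at C10.

**Step 7**
Reactants: 10
Product: 11, prismatomerin
Conditions: TBAF (1.1 equiv), AcOH (1.1 equiv), THF, 0 °C
Reagents that add atoms: none
Why: Buffered fluoride cleavage of the aryl silyl ether; the AcOH buffer protects the lactone, acetal and arylidene Michael acceptor from basic fluoride.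

## Compound list

1 | genipin, methyl (1R,4aS,7aS)-1-hydroxy-7-(hydroxymethyl)-1,4a,5,7a-tetrahydrocyclopenta[c]pyran-4-carboxylate | COC(=O)C1=CO[C@H]([C@H]2[C@@H]1CC=C2CO)O | starting material
2 | 1,10-anhydrogenipin (1S,5S,9S) | COC(=O)C1=CO[C@@H]2OCC3=CC[C@H]1[C@H]23 | intermediate
3 | allyl diethylphosphonoacetate | C=CCOC(=O)CP(=O)(OCC)OCC | starting material
4 | allyl (diethoxyphosphoryl)[(1R,5S,9S,10R)-1,10-anhydrogenipin-10-yl]acetate, C11 epimers | COC(=O)C1=CO[C@@H]2O[C@@H](C(C(=O)OCC=C)P(=O)(OCC)OCC)C3=CC[C@H]1[C@H]23 | intermediate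
5 | (diethoxyphosphoryl)[(1R,5S,9S,10R)-1,10-anhydrogenipin-10-yl]acetic acid, C11 epimers | COC(=O)C1=CO[C@@H]2O[C@@H](C(C(=O)O)P(=O)(OCC)OCC)C3=CC[C@H]1[C@H]23 | intermediate
6 | phenylselenenyl chloride | Cl[Se]c1ccccc1 | starting material (reagent)
7 | (1R,5S,7R,8S,9S,10R)-7α-phenylselanyl-11-phosphono tetracyclic lactone | COC(=O)C1=CO[C@@H]2O[C@H]3C(P(=O)(OCC)OCC)C(=O)O[C@]34[C@H]([Se]c5ccccc5)C[C@H]1[C@H]24 | intermediate
8 | (1R,5S,8S,9S,10R)-11-(diethoxyphosphoryl)-Δ6 tetracyclic lactone | COC(=O)C1=CO[C@@H]2O[C@H]3C(P(=O)(OCC)OCC)C(=O)O[C@]34C=C[C@H]1[C@H]24 | intermediate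
9 | 4-(tert-butyldimethylsilyloxy)benzaldehyde | O=Cc1ccc(O[Si](C)(C)C(C)(C)C)cc1 | starting material
10 | O-TBS-prismatomerin | COC(=O)C1=CO[C@@H]2O[C@H]3/C(=C\c4ccc(O[Si](C)(C)C(C)(C)C)cc4)C(=O)O[C@]34C=C[C@H]1[C@H]24 | intermediate
11 | prismatomerin (1R,5S,8S,9S,10S, E) | COC(=O)C1=CO[C@@H]2O[C@H]3/C(=C\c4ccc(O)cc4)C(=O)O[C@]34C=C[C@H]1[C@H]24 | target

## Summary

Total steps: 7. Longest linear sequence: 7 (from genipin).

Stereocentres: C5 and C9 come from genipin and are never touched; C1 is set in step 1, C10 in step 2, C8 in step 4 (the transient C7 centre is removed in step 5), and the E-benzylidene in step 6.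

Steps most likely to fail:

1. **Step 2 (proposed new C–H alkylation).** Risks are slow hydride abstraction because the ether oxygen is an acetal oxygen, loss of H-6 from the cation to a dienol ether, or attack at C7/C1. Fallback with known chemistry: oxidize genipin with MnO2 to the 10-aldehyde, carry out a Knoevenagel condensation with 3 (TiCl4, N-methylmorpholine) to the C10=C11 alkylidene phosphonoacetate, then close the THF ring by intramolecular oxa-Michael addition of the C1 hemiacetal OH to C10 (reversible, giving the convex-face adduct) to reach 4.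
2. **Step 4 (selenolactonization).** The selenium electrophile must engage the concave face of C7=C8 while a strained cis-fused lactone forms. Fallback: Pd(II)-catalysed aerobic Wacker-type oxidative lactonization of 5 (Pd(TFA)2, pyridine, O2, toluene, 80 °C), in which oxypalladation at C8 followed by β-hydride elimination toward C6 gives 8 directly without a chalcogen electrophile.
3. **Step 6 (HWE).** Risks are E/Z erosion and base-induced retro-oxa-Michael opening of the C10–O bond. Fallback: HWE of 8 with aqueous formaldehyde/K2CO3 to the α-methylene lactone, then Mizoroki–Heck arylation with 4-iodophenol (Pd(OAc)2, Ag2CO3) to install the E-4-hydroxybenzylidene, which also removes the protecting-group step.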